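(The constants used here come from no measurement; what happens was integrated by code.)

Amounts come first at this meeting, each as a fraction of the starting material charged, and this stood on the board:

    spent carrier + salt in the second phase ⇌ fresh carrier + spent salt in the second phase (K1 = 16, k1 = 2.29 M⁻¹ s⁻¹)
    starting material + fresh carrier → target + spent carrier (k2 = 58.5 M⁻¹ s⁻¹)
    crystals ⇌ target, rate k3*(cs3 - [target]) while solid is left; crystals form when [target] > cs3 (cs3 = 0.052 M, k3 = 0.138 s⁻¹)
    target → over-reaction product (k4 = 0.0314 s⁻¹)
starting material 0.40 M; salt in the second phase 1.30 equiv; spent carrier 2.5 mol%; time 2.0 min; volume of the second phase over the first 0.25
- what is said of target includes crystals
- in the second phase: salt in the second phase, spent salt in the second phase; everything else is in the first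
- charges count per volume of the first phase; a concentration in a rate is the amount of a species over the volume of its own phase; every rate counts per litre of the first phase
- crystals is a solid; its amount is given per volume of the solution
- run time (flask): 2.0 min
- ochre: doubling the dissolution coefficient of step 3, all else as stated
- blue: doubling the solubility in step 3, all else as stated
- green: doubling the amount of salt in the second phase, all else as stated
1. how much target and crystals together there is at 2.0 min, in percent of the starting material charged
2. the change that raises the amount of target and crystals together at 2.0 min, in percent of the starting material charged most ("none" if none brings more than 2 percentage points) (ochre / blue / green / none)
3. amount of target and crystals together at 2.0 min, in percent of the starting material charged, after green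

The first member reckoned that at the charges, with the carrier as spent carrier and the forward step alone, the cycle passes the whole charge in 0.140 min, far less than the run of 2.0 min, and that 1.30 equiv of salt outlasts the starting material, the limiting reagent. She therefore proposed treating conversion as an early event.

The second member answered that dissolved target has a half-life of 0.37 min by over-reaction alone, shorter than the run, and she turned to the crystals that feed the solution. Once the early surplus has gone, she wrote, and while crystals stand, she took dissolution to balance over-reaction, with dissolved target at a plateau of 0.106 of the charge. The meeting named the product of the over-reaction constant and this plateau the drain, 0.200 min⁻¹: the fraction of the charge lost per minute while crystals stand. In powers of ten, the over-reaction constant times the run gives 0.576, solubility over charge −0.886, and the dissolution share −0.0890, which add to −0.398.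

The third member added the early surplus: target above the plateau splits between crystals and over-reaction, and over-reaction takes a share of 0.185.

My own reckoning, as secretary, subtracts both losses and leaves 43.5%. The salt stands in neither loss of this formula, so I keep that figure for green. Ochre lowers the over-reaction's share of the surplus to 0.102, less than before, also raises the plateau, and reckons to 47.0%, a gain of 3.5 percentage points. Blue doubles the drain to 0.400 min⁻¹ while crystals stand, so I reckon it loses target.

The forecast gave 43.7%, ochre as best and 43.6% after green, holding that “More salt only speeds a step that already finishes early”.

The simulation gives 43.8%, best ochre at 3.5 points, blue −33 points, green −0.1 points, and 43.7% after green.

In the flask, target with crystals read 63.7% at 1.00 min and 43.8% at 2.00 min, a fall of 20 points against a drain of 0.200 min⁻¹, with crystals at 33.2%. The neighbouring flask holds the same amounts and is read at 3.0 min. Its extra time costs 0.200 of the charge, less than those crystals, so the reckoning gives 23.5%. That flask gives 23.8%, with crystals at 13.2% and over-reaction product at 76.2%.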